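**Retrosynthetic overview**

1. Atom labels follow the oxolane of the target: O1, C2 (CH bearing the catechol ring), C3 (CH bearing C9H2OH), C4 (carbinol bearing the veratryl CH2), C5 (CH2). Aryl, CH2OH and OH are all cis, so the C2/C3 cis pair cannot be left to equilibration.
2. Last C–C bond: C4–CH2Ar, by aryl Grignard opening of a spiro-oxirane on C4 (a ring that is not in the target), which the C9 hydroxyl directs onto a 4-methylideneoxolane; this sets C4.
3. Oxolane ring: O1–C5 closure of a 1,4-diol while C9 is still a C–B bond, because the C9 oxygen is also 1,4 to C5 and would otherwise compete with the C2 oxygen.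
4. Key disconnection C2–C3: enantioselective syn-allylboration of 3,4-bis(benzyloxy)benzaldehyde with a (Z)-but-2-ene-1,4-diyl bis(boronate) linchpin (Pt 1,4-diboration of a 2-substituted butadiene made by ethylene–alkyne metathesis). One boron makes C2–C3 and sets C2 and C3; the other stays as the masked C9 hydroxyl.
5. Ring order: oxolane (step 5), then spiro-oxirane (step 7, opened in step 8); hydrogenolysis of the benzyl ethers ends the route.

Key step: step 3

Remark: (R)-TRIP is assumed to direct allyl transfer to the Re face of the aryl aldehyde, as it does with simple allyl and crotyl pinacolboronates.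

**Route**

Step 1
Reactants: 1 tert-butyldimethyl(prop-2-yn-1-yloxy)silane; 2 ethylene
Product: 3 tert-butyldimethyl[(2-methylidenebut-3-en-1-yl)oxy]silane
Conditions: Grubbs second-generation catalyst (3 mol%), ethylene (1 atm), CH2Cl2, rt
Reagents that add atoms: none
Why: Ethylene–alkyne cross enyne metathesis should convert the terminal propargylic silyl ether into the 2-substituted buta-1,3-diene; no stereocentre is formed.

Step 2
Reactants: 3 tert-butyldimethyl[(2-methylidenebut-3-en-1-yl)oxy]silane; 4 bis(pinacolato)diboron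
Product: 5 2,2'-[(2E)-2-({[tert-butyl(dimethyl)silyl]oxy}methyl)but-2-ene-1,4-diyl]bis(4,4,5,5-tetramethyl-1,3,2-dioxaborolane) (the two CH2B groups cis)
Conditions: Pt(PPh3)4 (3 mol%), toluene, 80 °C
Reagents that add atoms: none
Why: Pt(0)-catalysed 1,4-diboration of a 1,3-diene (B–B oxidative addition, insertion of the s-cis diene, reductive elimination) should place one boron on each terminus and fix the two CH2B groups cis on the new alkene, the geometry that step 3 turns into the 2,3-cis pair.

Step 3
Reactants: 5 the bis(boronate) of step 2; 6 3,4-bis(benzyloxy)benzaldehyde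
Product: 8 (1R,2S)-1-[3,4-bis(benzyloxy)phenyl]-3-({[tert-butyl(dimethyl)silyl]oxy}methyl)-2-[(4,4,5,5-tetramethyl-1,3,2-dioxaborolan-2-yl)methyl]but-3-en-1-ol, via borate ester 7 (not isolated)
Conditions: (R)-TRIP phosphoric acid (5 mol%), 4 Å MS, toluene, −30 → 0 °C; then aq. NaHCO3
Reagents that add atoms: none
Why: The allyl group is transferred in a closed six-membered chair (type I allylboration): the aldehyde oxygen binds the boron of one CH2–B unit, the γ-carbon (the CH that carries the second CH2Bpin) bonds to the formyl carbon, and the phosphoric acid accelerates this by hydrogen bonding to a pinacol oxygen of the reacting boronate. The closest known reactions are the chiral phosphoric acid catalysed allyl- and crotylboration of aryl aldehydes with pinacol boronates and the uncatalysed allylboration of aldehydes with (Z)-but-2-ene-1,4-diyl bis(boronates) from diene diboration. No ring is closed; the step forms the C2–C3 bond, leaves C4 as a 1,1-disubstituted alkene and leaves C9 as a primary C–B bond that is no longer allylic and therefore inert. C2 is set by the catalyst ((R)-TRIP should send the allyl group to the Re face, giving 1R), and C3 is set relative to C2 by the chair together with the cis CH2B geometry of 5 (a Z-crotyl-type reagent gives the syn adduct, which is the 2,3-cis pair of the oxolane). The selectivity needed is between the two allylboron termini: the terminus that reacts does so through a CH γ-carbon and forms a tertiary centre, whereas the other would have to react through a fully substituted γ-carbon and form a quaternary centre with a CH2OTBS or CH2Bpin group axial in the chair.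

Step 4
Reactants: 8 the homoallylic alcohol of step 3
Product: 9 (1R,2S)-1-[3,4-bis(benzyloxy)phenyl]-3-methylidene-2-[(4,4,5,5-tetramethyl-1,3,2-dioxaborolan-2-yl)methyl]butane-1,4-diol
Conditions: TBAF, AcOH (1:1), THF, 0 °C → rt
Reagents that add atoms: none
Why: Buffered fluoride cleavage of the primary allylic silyl ether should free the C5 hydroxyl without touching the benzylic alcohol or the alkyl pinacolboronate.

Step 5
Reactants: 9 the 1,4-diol of step 4
Product: 10 2-{[(2R,3S)-2-[3,4-bis(benzyloxy)phenyl]-4-methylideneoxolan-3-yl]methyl}-4,4,5,5-tetramethyl-1,3,2-dioxaborolane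
Conditions: PPh3, DIAD, THF, 0 °C → rt
Reagents that add atoms: none
Why: Mitsunobu cyclodehydration of a 1,4-diol should activate the primary allylic hydroxyl as the oxyphosphonium ion and let the benzylic hydroxyl displace it (5-exo-tet), so that C2 keeps its configuration, while the C–B bond at C9 leaves no second oxygen to compete for C5.

Step 6
Reactants: 10 the borylmethyl oxolane of step 5
Product: 12 [(2R,3R)-2-[3,4-bis(benzyloxy)phenyl]-4-methylideneoxolan-3-yl]methanol, via borate ester 11 (not isolated)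
Conditions: NaBO3·4H2O, THF/H2O (1:1), rt
Reagents that add atoms: sodium perborate, [Na+].[O-]OB=O
Why: Perborate oxidation of the primary alkyl boronate (1,2-shift of carbon from boron to oxygen, then hydrolysis) should unmask the C9 hydroxyl without touching either stereocentre or the alkene.

Step 7
Reactants: 12 the homoallylic alcohol of step 6
Product: 13 [(3S,6R,7R)-6-[3,4-bis(benzyloxy)phenyl]-1,5-dioxaspiro[2.4]heptan-7-yl]methanol
Conditions: VO(acac)2 (5 mol%), t-BuOOH (in decane), CH2Cl2, 0 °C → rt
Reagents that add atoms: tert-butyl hydroperoxide, CC(C)(C)OO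
Why: In this hydroxyl-directed vanadium-catalysed epoxidation of a homoallylic alcohol the vanadate ester of the C9 hydroxyl should deliver oxygen to the face of the exocyclic alkene on which the CH2OH group sits, which sets C4 with its oxygen cis to CH2OH and to the aryl group.

Step 8
Reactants: 13 the spiro-oxirane of step 7; 14 (3,4-dimethoxyphenyl)magnesium bromide
Product: 15 (3R,4R,5R)-5-[3,4-bis(benzyloxy)phenyl]-3-[(3,4-dimethoxyphenyl)methyl]-4-(hydroxymethyl)oxolan-3-ol
Conditions: 14 (3 equiv), CuI (10 mol%), THF, −40 → 0 °C; then aq. NH4Cl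
Reagents that add atoms: none
Why: Copper-catalysed SN2 opening of the 2,2-disubstituted oxirane by the aryl Grignard reagent should occur at the unhindered CH2 carbon, leaving the C4–O bond and thus the C4 configuration untouched, and the cis CH2O–Mg group cannot reach the back side of the oxirane CH2.

Step 9
Reactants: 15 the bis(benzyl ether) of step 8
Product: 16 (3R,4R,5R)-5-(3,4-dihydroxyphenyl)-3-[(3,4-dimethoxyphenyl)methyl]-4-(hydroxymethyl)oxolan-3-ol
Conditions: H2 (1 atm), 10% Pd/C, EtOAc, rt
Reagents that add atoms: none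
Why: Hydrogenolysis of the two aryl benzyl ethers over palladium under neutral conditions should release the catechol, the cyclic benzylic ether C2–O1 being much slower to cleave, and no stereocentre is affected.

**Compound list**

1 | tert-butyldimethyl(prop-2-yn-1-yloxy)silane | C#CCO[Si](C)(C)C(C)(C)C | starting material
2 | ethylene | C=C | starting material
3 | tert-butyldimethyl[(2-methylidenebut-3-en-1-yl)oxy]silane | C=CC(=C)CO[Si](C)(C)C(C)(C)C | intermediate
4 | bis(pinacolato)diboron | CC1(C)OB(OC1(C)C)B1OC(C)(C)C(C)(C)O1 | starting material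
5 | 2,2'-[(2E)-2-({[tert-butyl(dimethyl)silyl]oxy}methyl)but-2-ene-1,4-diyl]bis(4,4,5,5-tetramethyl-1,3,2-dioxaborolane), CH2B groups cis | CC1(C)OB(C/C(CO[Si](C)(C)C(C)(C)C)=C\CB2OC(C)(C)C(C)(C)O2)OC1(C)C | intermediate
6 | 3,4-bis(benzyloxy)benzaldehyde | O=Cc1ccc(OCc2ccccc2)c(OCc2ccccc2)c1 | starting material
7 | 2-{[(1R,2S)-1-[3,4-bis(benzyloxy)phenyl]-3-({[tert-butyl(dimethyl)silyl]oxy}methyl)-2-[(4,4,5,5-tetramethyl-1,3,2-dioxaborolan-2-yl)methyl]but-3-en-1-yl]oxy}-4,4,5,5-tetramethyl-1,3,2-dioxaborolane | CC1(C)OB(O[C@@H](c2ccc(OCc3ccccc3)c(OCc3ccccc3)c2)[C@H](C(=C)CO[Si](C)(C)C(C)(C)C)CB4OC(C)(C)C(C)(C)O4)OC1(C)C | intermediate (not isolated)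
8 | (1R,2S)-1-[3,4-bis(benzyloxy)phenyl]-3-({[tert-butyl(dimethyl)silyl]oxy}methyl)-2-[(4,4,5,5-tetramethyl-1,3,2-dioxaborolan-2-yl)methyl]but-3-en-1-ol | O[C@@H](c1ccc(OCc2ccccc2)c(OCc2ccccc2)c1)[C@H](C(=C)CO[Si](C)(C)C(C)(C)C)CB3OC(C)(C)C(C)(C)O3 | intermediate
9 | (1R,2S)-1-[3,4-bis(benzyloxy)phenyl]-3-methylidene-2-[(4,4,5,5-tetramethyl-1,3,2-dioxaborolan-2-yl)methyl]butane-1,4-diol | O[C@@H](c1ccc(OCc2ccccc2)c(OCc2ccccc2)c1)[C@H](C(=C)CO)CB3OC(C)(C)C(C)(C)O3 | intermediate
10 | 2-{[(2R,3S)-2-[3,4-bis(benzyloxy)phenyl]-4-methylideneoxolan-3-yl]methyl}-4,4,5,5-tetramethyl-1,3,2-dioxaborolane | C=C1CO[C@@H](c2ccc(OCc3ccccc3)c(OCc3ccccc3)c2)[C@H]1CB4OC(C)(C)C(C)(C)O4 | intermediate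
11 | 2-{[(2R,3R)-2-[3,4-bis(benzyloxy)phenyl]-4-methylideneoxolan-3-yl]methoxy}-4,4,5,5-tetramethyl-1,3,2-dioxaborolane | C=C1CO[C@@H](c2ccc(OCc3ccccc3)c(OCc3ccccc3)c2)[C@H]1COB4OC(C)(C)C(C)(C)O4 | intermediate (not isolated)
12 | [(2R,3R)-2-[3,4-bis(benzyloxy)phenyl]-4-methylideneoxolan-3-yl]methanol | C=C1CO[C@@H](c2ccc(OCc3ccccc3)c(OCc3ccccc3)c2)[C@H]1CO | intermediate
13 | [(3S,6R,7R)-6-[3,4-bis(benzyloxy)phenyl]-1,5-dioxaspiro[2.4]heptan-7-yl]methanol | C1[C@]2(O1)CO[C@@H](c3ccc(OCc4ccccc4)c(OCc4ccccc4)c3)[C@H]2CO | intermediate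
14 | (3,4-dimethoxyphenyl)magnesium bromide (commercial THF solution) | COc1ccc([Mg]Br)cc1OC | starting material
15 | (3R,4R,5R)-5-[3,4-bis(benzyloxy)phenyl]-3-[(3,4-dimethoxyphenyl)methyl]-4-(hydroxymethyl)oxolan-3-ol | COc1ccc(C[C@]2(O)CO[C@@H](c3ccc(OCc4ccccc4)c(OCc4ccccc4)c3)[C@H]2CO)cc1OC | intermediate
16 | (3R,4R,5R)-5-(3,4-dihydroxyphenyl)-3-[(3,4-dimethoxyphenyl)methyl]-4-(hydroxymethyl)oxolan-3-ol | COc1ccc(C[C@]2(O)CO[C@@H](c3ccc(O)c(O)c3)[C@H]2CO)cc1OC | target

**Step count and risks**

Total steps: 9. Longest linear sequence: 9 steps (1 → 16); 6 and 14 are purchased.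

Step 3 (most at risk). What may go wrong: allyl transfer from the other boron terminus through the fully substituted γ-carbon, or weak facial control by the acid on this congested, doubly borylated reagent. The fallback makes the C2–C3 bond by an auxiliary-controlled anti-aldol reaction instead; it sets out from aldehyde 6 and comes back to the route at alcohol 12. The dianion of 2-methylprop-2-en-1-ol (n-BuLi, TMEDA) is carboxylated to 3-(hydroxymethyl)but-3-enoic acid F1. Silylation on both oxygens (TBSCl, imidazole) gives tert-butyldimethylsilyl 3-({[tert-butyl(dimethyl)silyl]oxy}methyl)but-3-enoate F2, and K2CO3 in aqueous methanol frees 3-({[tert-butyl(dimethyl)silyl]oxy}methyl)but-3-enoic acid F3. Its mixed pivalic anhydride F4 (PivCl, Et3N) acylates (R)-4-benzyl-1,3-oxazolidin-2-one (LiCl) to the N-acyl oxazolidinone F5. The magnesium chloride catalysed anti-aldol reaction of F5 with 6 (MgCl2, Et3N, TMSCl, EtOAc) should give the silylated anti adduct F6: the chelated (Z)-enolate is attacked on the face away from the benzyl group, and the anti relationship is the one that becomes 2,3-cis on the oxolane. Buffered TBAF removes both silyl groups to the diol imide F7. Mitsunobu closure as in step 5 gives the oxolane imide F8, C9 being masked here as the imide so that again only one hydroxyl can reach C5. LiBH4 then cleaves the auxiliary to give 12.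

Step 8. What may go wrong: magnesium halide induced 1,2-hydride shift of the oxirane to an aldehyde, or halide opening, outrunning aryl transfer. The fallback replaces the organometallic by a reductive cross-electrophile coupling; it sets out from oxirane 13 and comes back at 15. With NiCl2·glyme, 2,2'-bipyridine, NaI, Et3N·HCl and Zn in DMPU the oxirane should be opened by iodide at its CH2 carbon to (3R,4R,5R)-5-[3,4-bis(benzyloxy)phenyl]-4-(hydroxymethyl)-3-(iodomethyl)oxolan-3-ol F10. Its primary C–I bond is then coupled through the alkyl radical with 4-bromo-1,2-dimethoxybenzene, so that no Lewis acidic magnesium salt or basic organometallic is present and the C4–O bond is again untouched.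

Step 5. What may go wrong: activation of the benzylic instead of the allylic hydroxyl, with ionisation at C2 and loss of the 2,3-cis relationship, or elimination. The fallback puts the leaving group on the allylic oxygen in a separate step and closes the ring through a π-allylpalladium intermediate; it sets out from diol 9 and comes back at oxolane 10. Methyl chloroformate and pyridine at −20 °C should acylate the primary allylic hydroxyl selectively to (3S,4R)-4-[3,4-bis(benzyloxy)phenyl]-4-hydroxy-2-methylidene-3-[(4,4,5,5-tetramethyl-1,3,2-dioxaborolan-2-yl)methyl]butyl methyl carbonate F9. Pd(PPh3)4 in THF then ionises only this position, and the benzylic oxygen attacks the π-allyl terminus (Tsuji–Trost etherification; both termini give the same oxolane).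

**Further compounds**

F1 | step 3 | 3-(hydroxymethyl)but-3-enoic acid | OCC(=C)CC(=O)O
F2 | step 3 | tert-butyldimethylsilyl 3-({[tert-butyl(dimethyl)silyl]oxy}methyl)but-3-enoate | C=C(CO[Si](C)(C)C(C)(C)C)CC(=O)O[Si](C)(C)C(C)(C)C
F3 | step 3 | 3-({[tert-butyl(dimethyl)silyl]oxy}methyl)but-3-enoic acid | C=C(CO[Si](C)(C)C(C)(C)C)CC(=O)O
F4 | step 3 | 3-({[tert-butyl(dimethyl)silyl]oxy}methyl)but-3-enoic pivalic anhydride | C=C(CO[Si](C)(C)C(C)(C)C)CC(=O)OC(=O)C(C)(C)C
F5 | step 3 | (4R)-4-benzyl-3-[3-({[tert-butyl(dimethyl)silyl]oxy}methyl)but-3-enoyl]-1,3-oxazolidin-2-one | C=C(CO[Si](C)(C)C(C)(C)C)CC(=O)N1[C@H](Cc2ccccc2)COC1=O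
F6 | step 3 | (4R)-4-benzyl-3-[(2S,3R)-3-[3,4-bis(benzyloxy)phenyl]-2-(3-{[tert-butyl(dimethyl)silyl]oxy}prop-1-en-2-yl)-3-[(trimethylsilyl)oxy]propanoyl]-1,3-oxazolidin-2-one | C[Si](C)(C)O[C@@H](c1ccc(OCc2ccccc2)c(OCc2ccccc2)c1)[C@H](C(=C)CO[Si](C)(C)C(C)(C)C)C(=O)N3[C@H](Cc4ccccc4)COC3=O
F7 | step 3 | (4R)-4-benzyl-3-[(2S,3R)-3-[3,4-bis(benzyloxy)phenyl]-3-hydroxy-2-(3-hydroxyprop-1-en-2-yl)propanoyl]-1,3-oxazolidin-2-one | O[C@@H](c1ccc(OCc2ccccc2)c(OCc2ccccc2)c1)[C@H](C(=C)CO)C(=O)N3[C@H](Cc4ccccc4)COC3=O
F8 | step 3 | (4R)-4-benzyl-3-{[(2R,3S)-2-[3,4-bis(benzyloxy)phenyl]-4-methylideneoxolan-3-yl]carbonyl}-1,3-oxazolidin-2-one | C=C1CO[C@@H](c2ccc(OCc3ccccc3)c(OCc3ccccc3)c2)[C@H]1C(=O)N4[C@H](Cc5ccccc5)COC4=O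
F9 | step 5 | (3S,4R)-4-[3,4-bis(benzyloxy)phenyl]-4-hydroxy-2-methylidene-3-[(4,4,5,5-tetramethyl-1,3,2-dioxaborolan-2-yl)methyl]butyl methyl carbonate | O[C@@H](c1ccc(OCc2ccccc2)c(OCc2ccccc2)c1)[C@H](C(=C)COC(=O)OC)CB3OC(C)(C)C(C)(C)O3
F10 | step 8 | (3R,4R,5R)-5-[3,4-bis(benzyloxy)phenyl]-4-(hydroxymethyl)-3-(iodomethyl)oxolan-3-ol | IC[C@]1(O)CO[C@@H](c2ccc(OCc3ccccc3)c(OCc3ccccc3)c2)[C@H]1CO
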